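I decide to reckon this flask from its two ends before any integration runs.

| flask | substrate | reagent | initiator | time | remark |
|---|---|---|---|---|---|
| summer | 0.050 M (fed, over 1.00 h) | 2.00 equiv | 3.3 mol% | 2.0 h | all but substrate at the start; substrate goes in evenly over 1.00 h, the run ends at 2.0 h |
| spring | 0.050 M | 2.00 equiv | 3.3 mol% |  | one stirred flow tank at steady state, fed with the mixture as stated, mean residence time 20.0 h |
| dawn | 0.050 M | 2.00 equiv | 3.3 mol% | 2.0 h | everything together in a closed stirred flask, run for 2.0 h |
| autumn | 0.050 M | 2.00 equiv | 3.3 mol% |  | a single well-mixed tank run continuously and read at steady state, 2.0 h in it on average |

    initiator → 2 initiating radical (k1 = 1.6 × 10⁻⁵ /min)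
    substrate + initiating radical → capped initiator + first chain carrier (k2 = 1.6 × 10⁶ /M/s)
    reagent + first chain carrier → product + second chain carrier (k3 = 50000 /M/s)
    substrate + second chain carrier → released group + first chain carrier (k4 = 1.5 × 10⁵ /M/s)
    2 second chain carrier → ended chains A (k5 = 4 × 10⁷ /M/s)
    2 first chain carrier → ended chains B (k6 = 8 × 10⁸ /M/s)

- percent here means substrate units held: one ended chains B counts as two
- two of one species on the left: rate k times its square, two consumed each time
- the stated concentrations are those of everything mixed, before any reaction; amounts are the same in each set-up
- the feed brings no volume worth counting
- run time (summer): 2.0 h

* the set-up with the highest amount of product at the outlet or at the end, in percent of the substrate put in ("none" if the first two lie within 2 percentage points) (summer / spring / dawn / autumn / none)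
* amount of product at the outlet or at the end, in percent of the substrate put in, summer
* amount of product at the outlet or at the end, in percent of the substrate put in, spring
* amount of product at the outlet or at the end, in percent of the substrate put in, dawn
* amount of product at the outlet or at the end, in percent of the substrate put in, autumn

Let r be the chain rate, at which the reagent step and the substrate step both turn. The starting reagent is 0.100 M. Initiation gives 8.80 × 10⁻¹⁰ M/s, and I hold it fixed because the initiator half-life 30 d is far longer than any stay here.

In the first extreme, every chain ends by two first chain carriers meeting. Then r is the reagent constant times reagent times the root of initiation over twice that ending constant. That gives 3.71 × 10⁻⁶ M/s at the start, whatever the substrate: pseudo-first-order in reagent.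

In the second extreme, every chain ends by two second chain carriers meeting. Then r is proportional to substrate, 2.49 × 10⁻⁵ M/s at full substrate.

Both endings share one initiation, so the real r lies below both, and their inverse squares add. I call the substrate level where the two endings take equal shares the crossing concentration, 0.00745 M. Above it, r follows the first extreme.

Dawn therefore reaches at most 46.9 %, with substrate still above crossing. Autumn reaches at most 42.1 %. Summer's feed alone takes 8.94 min to bring substrate to crossing, and reaction during feeding can only delay that. Summer therefore starts below the first extreme, so I expect it a little under dawn. Spring on the first extreme would ask for 0.0728 M of product, more than the charge. So spring substrate must drop under crossing, and the second extreme caps it at 97.3 %.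

The forecast gives 43.2 % for summer, 97 % for spring, 46.2 % for dawn and 41.4 % for autumn, and names spring. Its ground: “Termination of the first carrier dominates until substrate runs low.” My ceilings for dawn and autumn stand above its values for those flasks .

The simulation gives 43.3 % for summer, 97.1 % for spring, 46.2 % for dawn and 41.4 % for autumn, so spring leads. The autumn tank holds substrate at 0.0293 M, 3.93 times the crossing concentration. In the spring tank, the charge not turned into product is 0.00147 M, less than the crossing concentration taken at the reagent left there, 0.00384 M.

(All constants are assumed; the run is a simulation.)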